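**Plan**

- Retrosynthetic cuts, in order: the O–Si bond; the aryl–allyl bond para to the ether oxygen (Stille); the biaryl bond (Suzuki–Miyaura); the C4a–H/C5–H pair (alkene reduction); the C3–C4 bond of ring A (key step); the two C=CH2 units (methylenation of a keto aryl ester); the ester C–O bond; the C8a–C1 bond (Michael addition to methyl acrylate).
- Enabling feature: the ether carbon C3 of ring A carries CH3, OAr, C2 and C4, so it maps onto the carbonyl carbon of an aryl ester after methylenation. C4 lies next to the ring-fusion carbon C4a, so an exocyclic methylene on ring B can attack an O-aryl oxocarbenium ion at C3. The hindered tertiary ether is therefore made by C–C and not by C–O bond formation.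
- Forward order: ring B comes from dihydrocarvone, the three-carbon arm is attached at C8a, ring A closes in step 7, the ring fusion is reduced, and the biaryl bond and the second allyl group are added last.
- Stereochemistry: C6 from (2R,5R)-dihydrocarvone; C8a from the chiral imine of (R)-1-phenylethylamine; C3 from the chair transition state of the ring closure (aryloxy axial, trans to the angular methyl); C4a from hydrogen-atom delivery anti to the angular methyl.

Key step: step 7

Remark: bicyclic compounds are numbered with C3 as the ether carbon, C4a (H) and C8a (CH3) as ring-fusion carbons and C6 as the ring B carbon bearing the oxygenated isopropyl group; commercial dihydrocarvone, a mixture of C2 epimers of the 5R series, is assumed usable as such because C2 becomes trigonal in step 1.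

**Route**

Step 1
Reactants: 1 (2R,5R)-dihydrocarvone; 2 (R)-1-phenylethylamine; 3 methyl acrylate
Product: 6 methyl 3-[(1S,4R)-1-methyl-2-oxo-4-(prop-1-en-2-yl)cyclohexyl]propanoate, via ketimine 4 (not isolated), via adduct ketimine 5 (not isolated)
Conditions: 2, toluene, reflux (Dean–Stark); then 3, THF, 45 °C; then 20% aq AcOH, rt
Reagents that add atoms: water, O
Why: Chiral-imine Michael addition (aza-ene-type reaction of the more substituted secondary enamine tautomer), in which the acrylate should add to the enamine face anti to the phenyl group of the auxiliary, so that the (R)-amine sets the (S) quaternary carbon with the new chain trans to the isopropenyl group, as is known for this ketone with vinyl ketone acceptors.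

Step 2
Reactants: 6 methyl 3-[(1S,4R)-1-methyl-2-oxo-4-(prop-1-en-2-yl)cyclohexyl]propanoate
Product: 7 methyl 3-[(1S,4R)-4-(2-hydroxypropan-2-yl)-1-methyl-2-oxocyclohexyl]propanoate
Conditions: Co(acac)2 (cat.), PhSiH3, O2 (1 atm), THF, rt
Reagents that add atoms: dioxygen, O=O
Why: Mukaiyama hydration, in which cobalt-hydride hydrogen-atom transfer to the 1,1-disubstituted alkene gives a tertiary radical that is trapped by O2 and reduced to the Markovnikov alcohol, with ketone and ester left untouched and no stereocenter formed.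

Step 3
Reactants: 7 methyl 3-[(1S,4R)-4-(2-hydroxypropan-2-yl)-1-methyl-2-oxocyclohexyl]propanoate
Product: 8 methyl 3-[(1S,4R)-1-methyl-2-oxo-4-(2-triethylsilyloxypropan-2-yl)cyclohexyl]propanoate
Conditions: Et3SiOTf, 2,6-lutidine, CH2Cl2, −78 → 0 °C
Reagents that add atoms: triethylsilyl triflate, CC[Si](CC)(CC)OS(=O)(=O)C(F)(F)F
Why: Silylation of a tertiary alcohol with a silyl triflate and a hindered base, which at low temperature should not enolsilylate the ketone and which masks the hydroxyl against the oxocarbenium ion of step 7.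

Step 4
Reactants: 8 methyl 3-[(1S,4R)-1-methyl-2-oxo-4-(2-triethylsilyloxypropan-2-yl)cyclohexyl]propanoate
Product: 9 3-[(1S,4R)-1-methyl-2-oxo-4-(2-triethylsilyloxypropan-2-yl)cyclohexyl]propanoic acid
Conditions: LiOH, THF/MeOH/H2O, rt; then dilute HCl to pH 4, 0 °C
Reagents that add atoms: lithium hydroxide, [Li+].[OH-]
Why: Saponification of an unhindered methyl ester, in which the quaternary α-carbon of the ketone cannot epimerize and the mild acidification spares the silyl ether.

Step 5
Reactants: 9 3-[(1S,4R)-1-methyl-2-oxo-4-(2-triethylsilyloxypropan-2-yl)cyclohexyl]propanoic acid; 10 2-bromo-4-chlorophenol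
Product: 11 2-bromo-4-chlorophenyl 3-[(1S,4R)-1-methyl-2-oxo-4-(2-triethylsilyloxypropan-2-yl)cyclohexyl]propanoate
Conditions: DCC, DMAP (cat.), CH2Cl2, 0 °C → rt
Reagents that add atoms: none
Why: Steglich esterification, in which the acidic phenol is acylated through the N-acylpyridinium ion under neutral conditions.

Step 6
Reactants: 11 2-bromo-4-chlorophenyl 3-[(1S,4R)-1-methyl-2-oxo-4-(2-triethylsilyloxypropan-2-yl)cyclohexyl]propanoate
Product: 13 2-bromo-4-chloro-1-({4-[(1S,4R)-1-methyl-2-methylidene-4-(2-triethylsilyloxypropan-2-yl)cyclohexyl]but-1-en-2-yl}oxy)benzene, via methylidene aryl ester 12 (not isolated)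
Conditions: Cp2TiMe2 (4 equiv), toluene/THF, 75 °C, dark; basic alumina
Reagents that add atoms: dimethyltitanocene, C[Ti](C)(C1C=CC=C1)C1C=CC=C1
Why: Petasis methylenation, in which Cp2Ti=CH2 formed on heating converts first the ketone and then the aryl ester carbonyl into C=CH2 through oxatitanacyclobutanes, without enolization and without touching aryl halides or the silyl ether.

Step 7
Reactants: 13 2-bromo-4-chloro-1-({4-[(1S,4R)-1-methyl-2-methylidene-4-(2-triethylsilyloxypropan-2-yl)cyclohexyl]but-1-en-2-yl}oxy)benzene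
Product: 16 (3R,6R,8aS)-3-(2-bromo-4-chlorophenoxy)-3,8a-dimethyl-6-(2-triethylsilyloxypropan-2-yl)-1,2,3,4,6,7,8,8a-octahydronaphthalene, via oxocarbenium ion 14 (not isolated), via tertiary C4a cation 15 (not isolated)
Conditions: Tf2NH (10 mol %), 4 Å MS, CH2Cl2 (0.01 M), −78 → −40 °C; Et3N quench
Reagents that add atoms: none
Why: Proposed new method: the acid should protonate the terminal carbon of the aryl enol ether, which is far more basic than the 1,1-disubstituted alkene, to give the tertiary O-aryl oxocarbenium ion 14; the exocyclic methylene carbon C4 then bonds to C3, and the resulting tertiary C4a cation 15 loses a C5 proton, which regenerates the acid. The closest known reaction types are Prins cyclizations of ketone-derived oxocarbenium ions and type 2 carbonyl-ene cyclizations of Lewis acid–ketone complexes onto 1,1-disubstituted alkenes, whereas alkene capture of an oxocarbenium ion carrying an aryl group on oxygen is without precedent. Ring A closes through a six-membered chair in which both alkene carbons become ring atoms (endo with respect to the alkene, exo with respect to the C=O+ bond). C3 is the only new stereocenter and is controlled by that chair: ring B holds the C8a–C8 bond equatorial and the angular methyl axial, the C3 methyl takes the equatorial site and the slimmer aryloxy group the axial one, trans to the angular methyl, and because 15 can reopen to 14 the same, more stable epimer should also prevail under equilibration. The step needs cation 15 to eliminate and not to alkylate the arene, which the deactivating bromine and chlorine atoms should secure, and it needs the tertiary ether to survive, which the low temperature and catalytic acid loading should allow. A C4=C4a alkene isomer from the alternative proton loss would not matter, since step 8 reduces both through the same C4a radical.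

Step 8
Reactants: 16 (3R,6R,8aS)-3-(2-bromo-4-chlorophenoxy)-3,8a-dimethyl-6-(2-triethylsilyloxypropan-2-yl)-1,2,3,4,6,7,8,8a-octahydronaphthalene
Product: 17 (3R,4aS,6R,8aS)-3-(2-bromo-4-chlorophenoxy)-3,8a-dimethyl-6-(2-triethylsilyloxypropan-2-yl)decahydronaphthalene
Conditions: Mn(dpm)3 (dpm = 2,2,6,6-tetramethylheptane-3,5-dionate, 10 mol %), PhSiH3, t-BuOOH, degassed i-PrOH, rt
Reagents that add atoms: none
Why: Metal-hydride hydrogen-atom-transfer hydrogenation, in which a hydrogen atom adds to C5 and the tertiary C4a radical should accept its hydrogen axially, anti to the angular methyl, to give the trans ring fusion, while the aryl halides, which a heterogeneous catalyst could cleave, stay inert.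

Step 9
Reactants: 18 4-bromophenol; 19 allyl bromide
Product: 20 1-bromo-4-(prop-2-en-1-yloxy)benzene
Conditions: K2CO3, acetone, reflux
Reagents that add atoms: none
Why: Williamson ether synthesis of a phenoxide with a reactive allylic halide.

Step 10
Reactants: 20 1-bromo-4-(prop-2-en-1-yloxy)benzene
Product: 21 4-bromo-2-(prop-2-en-1-yl)phenol
Conditions: N,N-diethylaniline, 200 °C
Reagents that add atoms: none
Why: Aromatic Claisen rearrangement followed by tautomerization, in which the two ortho positions are equivalent so that a single allylphenol should result.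

Step 11
Reactants: 21 4-bromo-2-(prop-2-en-1-yl)phenol
Product: 22 2-(prop-2-en-1-yl)-4-(4,4,5,5-tetramethyl-1,3,2-dioxaborolan-2-yl)phenol
Conditions: B2pin2, PdCl2(dppf) (cat.), KOAc, dioxane, 85 °C
Reagents that add atoms: bis(pinacolato)diboron, CC1(C)OB(OC1(C)C)B1OC(C)(C)C(C)(C)O1
Why: Miyaura borylation of an aryl bromide, which tolerates the free phenol and the allyl group under the weakly basic acetate conditions.

Step 12
Reactants: 17 (3R,4aS,6R,8aS)-3-(2-bromo-4-chlorophenoxy)-3,8a-dimethyl-6-(2-triethylsilyloxypropan-2-yl)decahydronaphthalene; 22 2-(prop-2-en-1-yl)-4-(4,4,5,5-tetramethyl-1,3,2-dioxaborolan-2-yl)phenol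
Product: 23 4-{5-chloro-2-[((3R,4aS,6R,8aS)-3,8a-dimethyl-6-(2-triethylsilyloxypropan-2-yl)decahydronaphthalen-3-yl)oxy]phenyl}-2-(prop-2-en-1-yl)phenol
Conditions: PdCl2(dppf) (cat.), K2CO3, dioxane/H2O, 85 °C
Reagents that add atoms: none
Why: Suzuki–Miyaura coupling, in which oxidative addition with this catalyst should occur at the C–Br bond only and leave the C–Cl bond for step 13.

Step 13
Reactants: 23 4-{5-chloro-2-[((3R,4aS,6R,8aS)-3,8a-dimethyl-6-(2-triethylsilyloxypropan-2-yl)decahydronaphthalen-3-yl)oxy]phenyl}-2-(prop-2-en-1-yl)phenol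
Product: 24 4-{2-[((3R,4aS,6R,8aS)-3,8a-dimethyl-6-(2-triethylsilyloxypropan-2-yl)decahydronaphthalen-3-yl)oxy]-5-(prop-2-en-1-yl)phenyl}-2-(prop-2-en-1-yl)phenol
Conditions: allyltributylstannane, Pd2(dba)3 (cat.), P(t-Bu)3, CsF, dioxane, 100 °C
Reagents that add atoms: allyltributylstannane, C=CC[Sn](CCCC)(CCCC)CCCC
Why: Stille coupling of an aryl chloride, in which the bulky electron-rich phosphine enables oxidative addition of zerovalent palladium to the C–Cl bond and fluoride activates the stannane for allyl transfer.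

Step 14
Reactants: 24 4-{2-[((3R,4aS,6R,8aS)-3,8a-dimethyl-6-(2-triethylsilyloxypropan-2-yl)decahydronaphthalen-3-yl)oxy]-5-(prop-2-en-1-yl)phenyl}-2-(prop-2-en-1-yl)phenol
Product: 25 4-{2-[((3R,4aS,6R,8aS)-6-(2-hydroxypropan-2-yl)-3,8a-dimethyldecahydronaphthalen-3-yl)oxy]-5-(prop-2-en-1-yl)phenyl}-2-(prop-2-en-1-yl)phenol
Conditions: Bu4NF, THF, 50 °C
Reagents that add atoms: none
Why: Fluoride-induced desilylation of the tertiary silyl ether, under non-acidic conditions that should spare the acid-labile tertiary alkyl aryl ether and the allyl groups.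

**Compound list**

1 | (2R,5R)-dihydrocarvone | C[C@@H]1CC[C@@H](C(C)=C)CC1=O | starting material
2 | (R)-1-phenylethylamine | C[C@@H](N)c1ccccc1 | starting material
3 | methyl acrylate | C=CC(=O)OC | starting material
4 | N-[(R)-1-phenylethyl] ketimine of dihydrocarvone (C2 epimers, in equilibrium with the secondary enamine) | CC1CC[C@@H](C(C)=C)CC1=N[C@H](C)c1ccccc1 | intermediate
5 | N-[(R)-1-phenylethyl] ketimine of keto ester 6 | COC(=O)CC[C@]1(C)CC[C@@H](C(C)=C)CC1=N[C@H](C)c1ccccc1 | intermediate
6 | methyl 3-[(1S,4R)-1-methyl-2-oxo-4-(prop-1-en-2-yl)cyclohexyl]propanoate | COC(=O)CC[C@]1(C)CC[C@@H](C(C)=C)CC1=O | intermediate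
7 | methyl 3-[(1S,4R)-4-(2-hydroxypropan-2-yl)-1-methyl-2-oxocyclohexyl]propanoate | COC(=O)CC[C@]1(C)CC[C@@H](C(C)(C)O)CC1=O | intermediate
8 | methyl 3-[(1S,4R)-1-methyl-2-oxo-4-(2-triethylsilyloxypropan-2-yl)cyclohexyl]propanoate | COC(=O)CC[C@]1(C)CC[C@@H](C(C)(C)O[Si](CC)(CC)CC)CC1=O | intermediate
9 | 3-[(1S,4R)-1-methyl-2-oxo-4-(2-triethylsilyloxypropan-2-yl)cyclohexyl]propanoic acid | OC(=O)CC[C@]1(C)CC[C@@H](C(C)(C)O[Si](CC)(CC)CC)CC1=O | intermediate
10 | 2-bromo-4-chlorophenol | Oc1ccc(Cl)cc1Br | starting material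
11 | 2-bromo-4-chlorophenyl 3-[(1S,4R)-1-methyl-2-oxo-4-(2-triethylsilyloxypropan-2-yl)cyclohexyl]propanoate | O=C(CC[C@]1(C)CC[C@@H](C(C)(C)O[Si](CC)(CC)CC)CC1=O)Oc1ccc(Cl)cc1Br | intermediate
12 | 2-bromo-4-chlorophenyl 3-[(1S,4R)-1-methyl-2-methylidene-4-(2-triethylsilyloxypropan-2-yl)cyclohexyl]propanoate | O=C(CC[C@]1(C)CC[C@@H](C(C)(C)O[Si](CC)(CC)CC)CC1=C)Oc1ccc(Cl)cc1Br | intermediate
13 | 2-bromo-4-chloro-1-({4-[(1S,4R)-1-methyl-2-methylidene-4-(2-triethylsilyloxypropan-2-yl)cyclohexyl]but-1-en-2-yl}oxy)benzene | C=C(CC[C@]1(C)CC[C@@H](C(C)(C)O[Si](CC)(CC)CC)CC1=C)Oc1ccc(Cl)cc1Br | intermediate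
14 | O-aryl oxocarbenium ion formed by C-protonation of the enol ether of 13 | CC(CC[C@]1(C)CC[C@@H](C(C)(C)O[Si](CC)(CC)CC)CC1=C)=[O+]c1ccc(Cl)cc1Br | intermediate
15 | bicyclic tertiary carbocation at C4a (C3–C4 bond formed) | Clc1ccc(O[C@]2(C)CC[C@]3(C)CC[C@@H](C(C)(C)O[Si](CC)(CC)CC)C[C+]3C2)c(Br)c1 | intermediate
16 | (3R,6R,8aS)-3-(2-bromo-4-chlorophenoxy)-3,8a-dimethyl-6-(2-triethylsilyloxypropan-2-yl)-1,2,3,4,6,7,8,8a-octahydronaphthalene (C4a=C5 alkene; aryloxy axial, trans to the angular methyl) | Clc1ccc(O[C@]2(C)CC[C@]3(C)CC[C@@H](C(C)(C)O[Si](CC)(CC)CC)C=C3C2)c(Br)c1 | intermediate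
17 | (3R,4aS,6R,8aS)-3-(2-bromo-4-chlorophenoxy)-3,8a-dimethyl-6-(2-triethylsilyloxypropan-2-yl)decahydronaphthalene (trans-fused) | Clc1ccc(O[C@]2(C)CC[C@]3(C)CC[C@@H](C(C)(C)O[Si](CC)(CC)CC)C[C@H]3C2)c(Br)c1 | intermediate
18 | 4-bromophenol | Oc1ccc(Br)cc1 | starting material
19 | allyl bromide | C=CCBr | starting material
20 | 1-bromo-4-(prop-2-en-1-yloxy)benzene | C=CCOc1ccc(Br)cc1 | intermediate
21 | 4-bromo-2-(prop-2-en-1-yl)phenol | C=CCc1cc(Br)ccc1O | intermediate
22 | 2-(prop-2-en-1-yl)-4-(4,4,5,5-tetramethyl-1,3,2-dioxaborolan-2-yl)phenol | C=CCc1cc(B2OC(C)(C)C(C)(C)O2)ccc1O | intermediate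
23 | 4-{5-chloro-2-[((3R,4aS,6R,8aS)-3,8a-dimethyl-6-(2-triethylsilyloxypropan-2-yl)decahydronaphthalen-3-yl)oxy]phenyl}-2-(prop-2-en-1-yl)phenol | Clc1ccc(O[C@]2(C)CC[C@]3(C)CC[C@@H](C(C)(C)O[Si](CC)(CC)CC)C[C@H]3C2)c(-c2ccc(O)c(CC=C)c2)c1 | intermediate
24 | 4-{2-[((3R,4aS,6R,8aS)-3,8a-dimethyl-6-(2-triethylsilyloxypropan-2-yl)decahydronaphthalen-3-yl)oxy]-5-(prop-2-en-1-yl)phenyl}-2-(prop-2-en-1-yl)phenol | C=CCc1ccc(O[C@]2(C)CC[C@]3(C)CC[C@@H](C(C)(C)O[Si](CC)(CC)CC)C[C@H]3C2)c(-c2ccc(O)c(CC=C)c2)c1 | intermediate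
25 | 4-{2-[((3R,4aS,6R,8aS)-6-(2-hydroxypropan-2-yl)-3,8a-dimethyldecahydronaphthalen-3-yl)oxy]-5-(prop-2-en-1-yl)phenyl}-2-(prop-2-en-1-yl)phenol (CNP0342687.1) | C=CCc1ccc(O[C@]2(C)CC[C@]3(C)CC[C@@H](C(C)(C)O)C[C@H]3C2)c(-c2ccc(O)c(CC=C)c2)c1 | target

**Step count**

Total: 14 steps. Longest linear sequence: 11 steps (steps 1–8 and 12–14); steps 9–11 prepare the boronate.

**Steps most likely to fail**

1. Step 7 (the step labelled as a new method). The oxocarbenium ion may be consumed by adventitious hydrolysis, by oligomerization or by reversion to the isomeric enol ether faster than the alkene captures it, or the ring may close with too little preference for the axial aryloxy group. The fallback uses known chemistry, keeps the C3–C4 ring closure, sets out from 13 and returns at 16. Hydrolysis of the enol ether of 13 with dilute oxalic acid in wet THF would give the methyl ketone F1. A type 2 carbonyl-ene cyclization with Me2AlCl (CH2Cl2, −78 to 0 °C), a reaction type established for methyl ketones tethered to 1,1-disubstituted alkenes, would then give the tertiary homoallylic alcohol F2. Its hydroxyl should be axial because the C5 hydrogen is passed to oxygen within the chair. The sodium alkoxide of F2 (NaH, toluene, rt) would be O-arylated with the diaryliodonium salt F3, prepared in one pot from 2-bromo-4-chloro-1-iodobenzene, mCPBA, TsOH and 1,3,5-trimethoxybenzene, to give 16.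

2. Step 8. Facial selectivity in the hydrogen delivery to the C4a radical may be poor, because the axial aryloxy group at C3 lies on the face that has to be attacked, and the cis-fused epimer would then form. The fallback sets out from 16 and returns at 17. Hydroboration of 16 (BH3·SMe2, THF, 0 °C to rt; then NaOH/H2O2) should add boron to C5 and hydrogen to C4a in a four-centre syn addition on the face opposite the angular methyl, where only the small hydrogen has to pass the aryloxy group. This would give the trans-fused C5 alcohol F4. Conversion into the S-methyl xanthate F5 (NaH, CS2, MeI) and Barton–McCombie deoxygenation with H3PO2/Et3N/AIBN in refluxing dioxane, chosen because phosphorus-centred radicals spare aryl bromides, would give 17.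

3. Step 13. Oxidative addition to the electron-rich aryl chloride may be sluggish, the phenoxide may be arylated in competition, and palladium hydride species may move the allyl double bonds into conjugation. The fallback reverses the polarity of the coupling, sets out from 23 and returns at 25. Silylation of the phenol (i-Pr3SiCl, imidazole, DMF) would give the triisopropylsilyl ether F6. Miyaura borylation of the chloride (Pd2(dba)3, XPhos, B2pin2, KOAc, dioxane, 100 °C) would give the arylboronate F7. Suzuki–Miyaura-type coupling with allyl bromide (Pd(PPh3)4, K2CO3, THF/H2O, 60 °C) would give the diallyl bis-silyl ether F8. Bu4NF in THF would then remove both silyl groups to give 25.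

**Further compounds**

F1 | step 7 | 4-[(1S,4R)-1-methyl-2-methylidene-4-(2-triethylsilyloxypropan-2-yl)cyclohexyl]butan-2-one | CC(=O)CC[C@]1(C)CC[C@@H](C(C)(C)O[Si](CC)(CC)CC)CC1=C
F2 | step 7 | (3R,6R,8aS)-3,8a-dimethyl-6-(2-triethylsilyloxypropan-2-yl)-1,2,3,4,6,7,8,8a-octahydronaphthalen-3-ol | O[C@]1(C)CC[C@]2(C)CC[C@@H](C(C)(C)O[Si](CC)(CC)CC)C=C2C1
F3 | step 7 | (2-bromo-4-chlorophenyl)(2,4,6-trimethoxyphenyl)iodonium p-toluenesulfonate | COc1cc(OC)c([I+]c2ccc(Cl)cc2Br)c(OC)c1.Cc1ccc(S(=O)(=O)[O-])cc1
F4 | step 8 | (3R,4aS,5R,6R,8aS)-3-(2-bromo-4-chlorophenoxy)-3,8a-dimethyl-6-(2-triethylsilyloxypropan-2-yl)decahydronaphthalen-5-ol | Clc1ccc(O[C@]2(C)CC[C@]3(C)CC[C@@H](C(C)(C)O[Si](CC)(CC)CC)[C@H](O)[C@H]3C2)c(Br)c1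
F5 | step 8 | O-[(3R,4aS,5R,6R,8aS)-3-(2-bromo-4-chlorophenoxy)-3,8a-dimethyl-6-(2-triethylsilyloxypropan-2-yl)decahydronaphthalen-5-yl] S-methyl carbonodithioate | Clc1ccc(O[C@]2(C)CC[C@]3(C)CC[C@@H](C(C)(C)O[Si](CC)(CC)CC)[C@H](OC(=S)SC)[C@H]3C2)c(Br)c1
F6 | step 13 | triisopropylsilyl ether of 23 | Clc1ccc(O[C@]2(C)CC[C@]3(C)CC[C@@H](C(C)(C)O[Si](CC)(CC)CC)C[C@H]3C2)c(-c2ccc(O[Si](C(C)C)(C(C)C)C(C)C)c(CC=C)c2)c1
F7 | step 13 | pinacol arylboronate from F6 (Bpin in place of Cl) | CC1(C)OB(c2ccc(O[C@]3(C)CC[C@]4(C)CC[C@@H](C(C)(C)O[Si](CC)(CC)CC)C[C@H]4C3)c(-c3ccc(O[Si](C(C)C)(C(C)C)C(C)C)c(CC=C)c3)c2)OC1(C)C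
F8 | step 13 | triisopropylsilyl ether of 24 | C=CCc1ccc(O[C@]2(C)CC[C@]3(C)CC[C@@H](C(C)(C)O[Si](CC)(CC)CC)C[C@H]3C2)c(-c2ccc(O[Si](C(C)C)(C(C)C)C(C)C)c(CC=C)c2)c1
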